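Ring A of this 6,8-diprenylflavonol is an acylphloroglucinol. Its C5–C6–C7–C8–C8a segment has the oxygen and prenyl pattern of a 2,4-diprenyl-3-oxoglutarate. C4a bears only the C4 carbonyl and is the CH3 carbon of a methyl ketone. Cutting C4a–C5 and C4a–C8a gives a [5+1] benzannulation. The terminal carbon of a diketone dianion that already holds ring B, C2, C3 and C4 is acylated twice by the diester, which closes and aromatises ring A with both prenyl groups in place. Precursors: MOM-protected diketone 12 and enol ether diester 6. The symmetry of ring A makes the later ring C closure unambiguous.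

Key step: step 6

Assumption: 3, 4, 6, 12, 14 and 15 are used as racemates, diastereomer mixtures or E/Z mixtures, because every one of these stereo-elements is erased before the achiral target is reached.

Remarks on the precursor design:
- (a) Diester 6 keeps one acidic hydrogen, its C4–H (the future C8–H). The dianion is therefore used in twofold amount, no free amide base is left when 6 is added, and the ring closure is run under equilibrating Mg(OMe)2/MeOH rather than under excess amide.
- (b) Only the E isomer of 6 (C1 ester cis to the C4 arm) can fold directly. Step 2 is therefore run under non-chelating conditions, and the Z isomer is expected to converge through the C8 dienolate of 14.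

Step 1
Reactants: 1 dimethyl 1,3-acetonedicarboxylate; 2 prenyl bromide (1-bromo-3-methylbut-2-ene)
Product: 4 dimethyl 2,4-bis(3-methylbut-2-enyl)-3-oxopentanedioate (dl/meso mixture), via monoprenyl keto diester 3 (not isolated)
Conditions: NaH (1.05 equiv), THF, 0 °C, then 2 (1.0 equiv), rt; same cycle repeated once in the same flask
Reagents that add atoms: prenyl bromide 2, CC(C)=CCBr
Why: Two successive SN2 alkylations of the stabilised β-keto diester enolate should give the 2,4-pattern, because after the first prenylation the untouched C4 methylene is both the more acidic and the less hindered site, and the dl/meso ratio is irrelevant since both centres become sp2 later.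

Step 2
Reactants: 4 dimethyl 2,4-bis(3-methylbut-2-enyl)-3-oxopentanedioate; 5 chloromethyl methyl ether
Product: 6 dimethyl 3-(methoxymethoxy)-2,4-bis(3-methylbut-2-enyl)pent-2-enedioate (racemic, E/Z mixture with E favoured)
Conditions: NaH (1.05 equiv), THF–DMPU 4:1, 0 °C; 5 (1.2 equiv), 0 °C → rt; chromatography on Et3N-deactivated silica
Reagents that add atoms: chloromethyl methyl ether 5, COCCl
Why: O-alkylation of a β-keto ester enolate by a hard, oxocarbenium-like electrophile, in which the fully substituted α-carbon blocks C-alkylation, one equivalent of base leaves the second α-position untouched, and the dissociating medium should favour the E isomer that can later close ring A.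

Step 3
Reactants: 7 2-chloro-3',4'-dihydroxyacetophenone
Product: 9 2,3',4'-trihydroxyacetophenone [1-(3,4-dihydroxyphenyl)-2-hydroxyethan-1-one], via formate ester 8 (not isolated)
Conditions: HCO2Na (3 equiv), HCO2H (cat.), EtOH–H2O 1:1, reflux, N2
Reagents that add atoms: sodium formate, [Na+].[O-]C=O
Why: SN2 displacement of the activated phenacyl chloride by formate followed by solvolysis of the labile formate ester in the same weakly acidic medium, which the free catechol tolerates.

Step 4
Reactants: 9 2,3',4'-trihydroxyacetophenone; 5 chloromethyl methyl ether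
Product: 10 1-[3,4-bis(methoxymethoxy)phenyl]-2-(methoxymethoxy)ethan-1-one
Conditions: 5 (4.5 equiv), i-Pr2NEt (6 equiv), n-Bu4NI (cat.), CH2Cl2, 0 → 35 °C
Reagents that add atoms: chloromethyl methyl ether 5, COCCl
Why: Standard MOM ether formation on both phenols and the primary alcohol in one operation, giving acetal groups that are inert to amide bases and methoxide and that can all be removed together at the end.

Step 5
Reactants: 10 1-[3,4-bis(methoxymethoxy)phenyl]-2-(methoxymethoxy)ethan-1-one; 11 1-acetylbenzotriazole
Product: 12 1-[3,4-bis(methoxymethoxy)phenyl]-2-(methoxymethoxy)butane-1,3-dione (racemic, keto/enol mixture)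
Conditions: LiN(SiMe3)2 (2.1 equiv), THF, −78 °C; 11 (1.05 equiv), −78 → 0 °C; AcOH quench
Reagents that add atoms: 1-acetylbenzotriazole 11, CC(=O)n1nnc2ccccc21
Why: Crossed Claisen-type C-acylation of a preformed lithium enolate with an N-acylbenzotriazole, an acyl donor known to favour attack at carbon, where 10 has a single enolisable position and the second equivalent of base stores the more acidic product as its enolate.

Step 6
Reactants: 12 1-[3,4-bis(methoxymethoxy)phenyl]-2-(methoxymethoxy)butane-1,3-dione; 6 dimethyl 3-(methoxymethoxy)-2,4-bis(3-methylbut-2-enyl)pent-2-enedioate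
Product: 15 1-[3,4-bis(methoxymethoxy)phenyl]-3-[2,6-dihydroxy-4-(methoxymethoxy)-3,5-bis(3-methylbut-2-enyl)phenyl]-2-(methoxymethoxy)propane-1,3-dione (racemic), via dilithium dianion 13 (not isolated), via open-chain triketo ester 14 (not isolated)
Conditions: 12 (2.0 equiv), LiN(i-Pr)2 (4.0 equiv), THF, −78 → 0 °C; 6 (1.0 equiv), THF, −78 → 0 °C; then Mg(OMe)2 (5 equiv), MeOH, 50 °C; AcOH quench at 0 °C (pH 5–6); surplus 12 recovered
Reagents that add atoms: none
Why: Proposed new method: the terminal CH2 carbanion of dianion 13, its most nucleophilic site and the only second deprotonation site that the aryl ketone allows, should add to the unconjugated ester of 6 (the other ester is a far less electrophilic push–pull vinylogous carbonate) and expel methoxide to give 14, while the second equivalent of 13 takes up the newly acidified C4a–H and C8–H. After the switch to Mg(OMe)2/MeOH, all proton transfers and the E/Z interconversion of the C6=C7 push–pull alkene (through the C8 dienolate) become reversible, the magnesium chelate of the C4/C8a dicarbonyl presents C4a to the remaining ester, a 6-exo-trig Dieckmann-type Claisen closure forms C4a–C5, and loss of methanol with enolisation of C4a–H and C8–H aromatises ring A irreversibly. The closest known reactions are the terminal acylation of 1,3-diketone dianions by esters and the Mg(OMe)2-induced Claisen cyclisation of 3,5,7-triketo esters to acylphloroglucinols; what is new is their union in one flask at a single carbon and the use of an enol-ether-masked, 2,4-dialkylated oxoglutarate as the double acyl donor. No stereocentre is created, since C8 of 6 becomes sp2 and C3 stays racemic until step 7 removes it. The step needs C- over O-acylation and Claisen over aldol or pyranone folding: carbon attack is secured by the dianion, aldol closures through C6 or C8 would have to attack enolate-masked ketones and build quaternary carbons in rings that cannot aromatise, and O-acylation to the 2-pyranone is reversed by methoxide, so only the aromatic product should accumulate. The one weak point of 6, its remaining C4–H, is held in the alkene plane by A(1,3) strain and should therefore be removed slowly, and masking C7 as the MOM ether delivers that oxygen already protected.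

Step 7
Reactants: 15 1-[3,4-bis(methoxymethoxy)phenyl]-3-[2,6-dihydroxy-4-(methoxymethoxy)-3,5-bis(3-methylbut-2-enyl)phenyl]-2-(methoxymethoxy)propane-1,3-dione
Product: 17 2-(3,4-dihydroxyphenyl)-3,5,7-trihydroxy-6,8-bis(3-methylbut-2-enyl)-4H-chromen-4-one (6,8-diprenylquercetin), via tetra-MOM flavone 16 (not isolated)
Conditions: HCl (ca. 1 M, from conc. aq HCl), MeOH–THF, 45 °C, Ar; stopped at full conversion
Reagents that add atoms: none
Why: Acid-catalysed cyclodehydration of an o-hydroxyaryl 1,3-diketone (the closing stage of a Baker–Venkataraman flavone synthesis), in which either of the two equivalent ortho hydroxyls adds to the aryl ketone C2 and water is lost with the C3 stereocentre, is followed by methanolysis of the four MOM acetals, while dilute acid and moderate temperature should leave the trisubstituted prenyl alkenes unprotonated.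

Compound list
1 | dimethyl 1,3-acetonedicarboxylate | COC(=O)CC(=O)CC(=O)OC | starting material
2 | prenyl bromide (1-bromo-3-methylbut-2-ene) | CC(C)=CCBr | starting material
3 | dimethyl 2-(3-methylbut-2-enyl)-3-oxopentanedioate (racemic, not isolated) | COC(=O)CC(=O)C(CC=C(C)C)C(=O)OC | intermediate
4 | dimethyl 2,4-bis(3-methylbut-2-enyl)-3-oxopentanedioate (dl/meso mixture) | COC(=O)C(CC=C(C)C)C(=O)C(CC=C(C)C)C(=O)OC | intermediate
5 | chloromethyl methyl ether | COCCl | starting material
6 | dimethyl 3-(methoxymethoxy)-2,4-bis(3-methylbut-2-enyl)pent-2-enedioate (racemic, E/Z mixture) | COC(=O)C(CC=C(C)C)=C(OCOC)C(CC=C(C)C)C(=O)OC | intermediate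
7 | 2-chloro-3',4'-dihydroxyacetophenone | O=C(CCl)c1ccc(O)c(O)c1 | starting material
8 | 2-(3,4-dihydroxyphenyl)-2-oxoethyl formate (not isolated) | O=COCC(=O)c1ccc(O)c(O)c1 | intermediate
9 | 1-(3,4-dihydroxyphenyl)-2-hydroxyethan-1-one | O=C(CO)c1ccc(O)c(O)c1 | intermediate
10 | 1-[3,4-bis(methoxymethoxy)phenyl]-2-(methoxymethoxy)ethan-1-one | COCOCC(=O)c1ccc(OCOC)c(OCOC)c1 | intermediate
11 | 1-acetylbenzotriazole | CC(=O)n1nnc2ccccc21 | starting material
12 | 1-[3,4-bis(methoxymethoxy)phenyl]-2-(methoxymethoxy)butane-1,3-dione (racemic) | CC(=O)C(OCOC)C(=O)c1ccc(OCOC)c(OCOC)c1 | intermediate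
13 | dilithium bis-enolate (dianion) of 12 (not isolated) | [Li+].[Li+].C=C([O-])C(OCOC)=C([O-])c1ccc(OCOC)c(OCOC)c1 | intermediate
14 | methyl 9-[3,4-bis(methoxymethoxy)phenyl]-3,8-bis(methoxymethoxy)-2,4-bis(3-methylbut-2-enyl)-5,7,9-trioxonon-2-enoate (stereoisomer mixture, drawn neutral, not isolated) | COC(=O)C(CC=C(C)C)=C(OCOC)C(CC=C(C)C)C(=O)CC(=O)C(OCOC)C(=O)c1ccc(OCOC)c(OCOC)c1 | intermediate
15 | 1-[3,4-bis(methoxymethoxy)phenyl]-3-[2,6-dihydroxy-4-(methoxymethoxy)-3,5-bis(3-methylbut-2-enyl)phenyl]-2-(methoxymethoxy)propane-1,3-dione (racemic) | COCOC(C(=O)c1ccc(OCOC)c(OCOC)c1)C(=O)c1c(O)c(CC=C(C)C)c(OCOC)c(CC=C(C)C)c1O | intermediate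
16 | 2-[3,4-bis(methoxymethoxy)phenyl]-5-hydroxy-3,7-bis(methoxymethoxy)-6,8-bis(3-methylbut-2-enyl)-4H-chromen-4-one (not isolated) | COCOc1ccc(cc1OCOC)-c1oc2c(CC=C(C)C)c(OCOC)c(CC=C(C)C)c(O)c2c(=O)c1OCOC | intermediate
17 | 2-(3,4-dihydroxyphenyl)-3,5,7-trihydroxy-6,8-bis(3-methylbut-2-enyl)-4H-chromen-4-one (achiral) | CC(C)=CCc1c(O)c(CC=C(C)C)c2oc(-c3ccc(O)c(O)c3)c(O)c(=O)c2c1O | target

Total step count: 7. Longest linear sequence: 5 steps (steps 3, 4, 5, 6, 7). The diester branch (steps 1 and 2) joins at step 6.

Steps most likely to fail

**Step 6.**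
- Proton transfer from the C4–H of 6 to the dianion may outrun acylation and return both partners unchanged.
- The sequence may also stall at the open-chain stage, divert to lactonisation, or suffer exchange of the enol MOM ether by methoxide before ring closure.
- The fallback uses known chemistry. It sets out from 10, 2 and 5, takes ring A from the aromatic pool, and comes back to the route at 17.
- 2,4,6-Trihydroxybenzaldehyde F1 is C-prenylated twice with 2 (aq KOH, 0 °C, the phenolate C-alkylation used for diprenyl acylphloroglucinols). This gives 2,4,6-trihydroxy-3,5-bis(3-methylbut-2-enyl)benzaldehyde F2.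
- With 5 (NaH, DMF), F2 is converted into 2,4,6-tris(methoxymethoxy)-3,5-bis(3-methylbut-2-enyl)benzaldehyde F3.
- The lithium enolate of 10 (LiN(i-Pr)2, THF, −78 °C) adds to F3 to give the aldol adduct F4.
- Dess–Martin oxidation (NaHCO3-buffered CH2Cl2) then gives the hexa-MOM 1,3-diketone F5.
- The conditions of step 7 remove all six acetals from F5 and close ring C to give 17.

**Step 7.**
- Protonation of the prenyl alkenes may compete with acetal cleavage. The neighbouring C5 or C7 hydroxyl (chroman formation) or methanol would then add.
- The fallback separates ring closure from deprotection and removes the protic acid from the deprotection. It sets out from 15 and comes back at 17.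
- Ring C is closed first without touching the acetals (PPTS cat., toluene, molecular sieves, 70 °C), and 16 is isolated.
- The four MOM ethers are then exchanged for silyl ethers with Me3SiOTf and 2,2'-bipyridyl (MeCN, 0 °C → rt), a medium without free Brønsted acid. This gives the tetrakis(trimethylsilyl) ether F6. Silylation of the chelated 5-OH as well would be of no consequence.
- Added water cleaves F6 to 17 in the same flask.

**Step 5.**
- O-acetylation of the enolate, or proton exchange between product and enolate, may limit conversion.
- The fallback replaces acylation by addition and oxidation. It sets out from 10 and comes back at 12.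
- The lithium enolate of 10 (LiN(i-Pr)2, THF, −78 °C) is added to acetaldehyde to give the β-hydroxy ketone F7 as a diastereomer mixture.
- Dess–Martin periodinane (CH2Cl2, NaHCO3) oxidises F7 to 12.

Further compounds
F1 | step 6 | 2,4,6-trihydroxybenzaldehyde | O=Cc1c(O)cc(O)cc1O
F2 | step 6 | 2,4,6-trihydroxy-3,5-bis(3-methylbut-2-enyl)benzaldehyde | O=Cc1c(O)c(CC=C(C)C)c(O)c(CC=C(C)C)c1O
F3 | step 6 | 2,4,6-tris(methoxymethoxy)-3,5-bis(3-methylbut-2-enyl)benzaldehyde | O=Cc1c(OCOC)c(CC=C(C)C)c(OCOC)c(CC=C(C)C)c1OCOC
F4 | step 6 | 1-[3,4-bis(methoxymethoxy)phenyl]-3-hydroxy-2-(methoxymethoxy)-3-[2,4,6-tris(methoxymethoxy)-3,5-bis(3-methylbut-2-enyl)phenyl]propan-1-one (racemic diastereomer mixture) | COCOC(C(=O)c1ccc(OCOC)c(OCOC)c1)C(O)c1c(OCOC)c(CC=C(C)C)c(OCOC)c(CC=C(C)C)c1OCOC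
F5 | step 6 | 1-[3,4-bis(methoxymethoxy)phenyl]-2-(methoxymethoxy)-3-[2,4,6-tris(methoxymethoxy)-3,5-bis(3-methylbut-2-enyl)phenyl]propane-1,3-dione (racemic) | COCOC(C(=O)c1ccc(OCOC)c(OCOC)c1)C(=O)c1c(OCOC)c(CC=C(C)C)c(OCOC)c(CC=C(C)C)c1OCOC
F6 | step 7 | 2-[3,4-bis(trimethylsilyloxy)phenyl]-5-hydroxy-6,8-bis(3-methylbut-2-enyl)-3,7-bis(trimethylsilyloxy)-4H-chromen-4-one | C[Si](C)(C)Oc1ccc(cc1O[Si](C)(C)C)-c1oc2c(CC=C(C)C)c(O[Si](C)(C)C)c(CC=C(C)C)c(O)c2c(=O)c1O[Si](C)(C)C
F7 | step 5 | 1-[3,4-bis(methoxymethoxy)phenyl]-3-hydroxy-2-(methoxymethoxy)butan-1-one (racemic diastereomer mixture) | CC(O)C(OCOC)C(=O)c1ccc(OCOC)c(OCOC)c1
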